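**Assumption:** the target (marchantin A) has no stereocentre and no stable stereo-axis, so it is a single achiral compound and no configuration has to be set. Equivalents, concentrations and yield expectations are planning values, not tested results.

## Retrosynthetic overview

1. The ring-C catechol is unmasked last by Dakin oxidation of a macrocyclic salicylaldehyde; the CHO is a masked OH placed early by ortho-formylation.
2. The macrocycle is closed at an aryl–CH2 bond, not at CH2–CH2: the ring-D aryl radical (from C–Br) adds to a ring-A vinyl group.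
3. The other bridge (B–C) is made the same way but intermolecularly: ring-C aryl radical (from C–I) plus ring-B styrene.
4. Both diaryl ethers come from catechol and a bromo-iodobenzene (Ullmann at iodide); vinyl groups come from Suzuki coupling; iodides from para-iodination of the phenols.
5. Ring order: all four benzene rings are bought; the only ring formed is the macrocycle (step 9).

## Route

**Step 1**
Reactants: 1 catechol (benzene-1,2-diol); 2 1-bromo-4-iodobenzene
Product: 3 2-(4-bromophenoxy)phenol
Conditions: 1 (3 equiv), CuI (10 mol%), picolinic acid (20 mol%), K3PO4 (2 equiv), DMSO, 80 °C, Ar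
Reagents that add atoms: none
Why: Ullmann-type Cu-catalysed O-arylation; C–I reacts far faster than C–Br, so the bromide survives, and excess catechol plus the lower reactivity of the hindered mono-ether limit double arylation.

**Step 2**
Reactants: 3 2-(4-bromophenoxy)phenol
Product: 5 3-(4-bromophenoxy)-2-hydroxybenzaldehyde, via salicyl alcohol 4 (not isolated)
Conditions: MgCl2 (1.5 equiv), Et3N (3.8 equiv), (CH2O)n (6.8 equiv), MeCN, reflux; then 1 M HCl
Reagents that add atoms: paraformaldehyde (formaldehyde), C=O
Why: Casnati–Skattebøl ortho-formylation; the magnesium phenoxide delivers formaldehyde to the only free ortho carbon and a second formaldehyde oxidises the hydroxymethyl intermediate by hydride transfer.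

**Step 3**
Reactants: 5 3-(4-bromophenoxy)-2-hydroxybenzaldehyde
Product: 6 3-(4-bromophenoxy)-2-hydroxy-5-iodobenzaldehyde
Conditions: NIS (1.05 equiv), TFA (0.3 equiv), MeCN, rt
Reagents that add atoms: N-iodosuccinimide, O=C1CCC(=O)N1I
Why: Electrophilic aromatic iodination; both ortho positions of the phenol are occupied, so the para carbon is the only activated site, and the bromophenyl ether ring is deactivated.

**Step 4**
Reactants: 1 catechol (benzene-1,2-diol); 7 1-bromo-3-iodobenzene
Product: 8 2-(3-bromophenoxy)phenol
Conditions: 1 (3 equiv), CuI (10 mol%), picolinic acid (20 mol%), K3PO4 (2 equiv), DMSO, 80 °C, Ar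
Reagents that add atoms: none
Why: Ullmann-type Cu-catalysed O-arylation, selective for iodide over bromide as in step 1.

**Step 5**
Reactants: 8 2-(3-bromophenoxy)phenol
Product: 9 2-(3-ethenylphenoxy)phenol
Conditions: CH2=CHBF3K (1.3 equiv), PdCl2(dppf) (3 mol%), K2CO3 (3 equiv), THF/H2O 9:1, 80 °C; BHT added on work-up
Reagents that add atoms: potassium vinyltrifluoroborate, C=C[B-](F)(F)F.[K+]
Why: Suzuki–Miyaura vinylation (Molander conditions); the free phenol is tolerated.

**Step 6**
Reactants: 6 3-(4-bromophenoxy)-2-hydroxy-5-iodobenzaldehyde; 9 2-(3-ethenylphenoxy)phenol (3 equiv, 0.6 M)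
Product: 10 3-(4-bromophenoxy)-2-hydroxy-5-[2-[3-(2-hydroxyphenoxy)phenyl]ethyl]benzaldehyde
Conditions: Bu3SnH (1.3 equiv) and AIBN (0.2 equiv) added over 4 h, benzene, 80 °C, Ar; excess 9 recovered
Reagents that add atoms: none
Why: Radical-chain anti-Markovnikov hydroarylation of a styrene (reductive Meerwein/Giese-type); Bu3Sn• abstracts iodine far faster than bromine, the aryl radical adds to the terminal CH2, and the benzylic radical is reduced by Bu3SnH.

**Step 7**
Reactants: 10 3-(4-bromophenoxy)-2-hydroxy-5-[2-[3-(2-hydroxyphenoxy)phenyl]ethyl]benzaldehyde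
Product: 11 3-(4-bromophenoxy)-2-hydroxy-5-[2-[3-(2-hydroxy-5-iodophenoxy)phenyl]ethyl]benzaldehyde
Conditions: NIS (1.0 equiv), TsOH·H2O (5 mol%), MeCN, 0 °C to rt
Reagents that add atoms: N-iodosuccinimide, O=C1CCC(=O)N1I
Why: Electrophilic aromatic iodination para to the ring-A hydroxyl; ring A is the only ring with a free phenol-activated position, since ring C is fully substituted ortho/para and carries CHO.

**Step 8**
Reactants: 11 3-(4-bromophenoxy)-2-hydroxy-5-[2-[3-(2-hydroxy-5-iodophenoxy)phenyl]ethyl]benzaldehyde
Product: 12 3-(4-bromophenoxy)-5-[2-[3-(5-ethenyl-2-hydroxyphenoxy)phenyl]ethyl]-2-hydroxybenzaldehyde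
Conditions: CH2=CHBF3K (1.2 equiv), PdCl2(dppf) (3 mol%), K2CO3 (3 equiv), THF/H2O 9:1, 55 °C
Reagents that add atoms: potassium vinyltrifluoroborate, C=C[B-](F)(F)F.[K+]
Why: Suzuki–Miyaura vinylation; at 55 °C oxidative addition into C–I is much faster than into the electron-rich C–Br, which is kept for step 9.

**Step 9**
Reactants: 12 3-(4-bromophenoxy)-5-[2-[3-(5-ethenyl-2-hydroxyphenoxy)phenyl]ethyl]-2-hydroxybenzaldehyde
Product: 13 macrocyclic salicylaldehyde (marchantin A with CHO in place of the ring-C hydroxyl meta to the ethylene bridge)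
Conditions: Bu3SnH (1.5 equiv) and AIBN (0.3 equiv) in t-BuOH by syringe pump over 12 h into 12 (1 mM) in t-BuOH, 82 °C, Ar
Reagents that add atoms: none
Why: Proposed new method: Bu3Sn• abstracts Br from the 4-aryloxyphenyl bromide and the aryl radical adds endo to the terminal carbon of the ring-A styrene (about 1e8 M-1 s-1 times effective molarity, roughly 1e6 s-1, against H-abstraction from t-BuOH or from about 0.5 mM Bu3SnH), then the benzylic radical is reduced by Bu3SnH; there is no ortho-aryloxy group, so no dibenzofuran-type side cyclisation; the closest known reaction types are Porter-type tin-hydride radical macrocyclisation onto a terminal alkene and the intermolecular aryl-radical hydroarylation of step 6; no stereocentre is formed.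

**Step 10**
Reactants: 13 macrocyclic salicylaldehyde
Product: 15 marchantin A, via aryl formate 14 (not isolated)
Conditions: 30% H2O2 (1.5 equiv), B(OH)3 (5 equiv), H2SO4 (cat.), THF, rt, Ar
Reagents that add atoms: hydrogen peroxide, OO
Why: Dakin oxidation; the ortho-hydroxyaryl group migrates to oxygen and the formate hydrolyses in the aqueous acid, while boric acid complexes the new catechol and protects it from over-oxidation; the product has no stereocentre.

## Compound list

1 | catechol (benzene-1,2-diol) | Oc1ccccc1O | starting material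
2 | 1-bromo-4-iodobenzene | Brc1ccc(I)cc1 | starting material
3 | 2-(4-bromophenoxy)phenol | Oc1ccccc1Oc1ccc(Br)cc1 | intermediate
4 | 2-(4-bromophenoxy)-6-(hydroxymethyl)phenol (magnesium phenoxide in the flask, not isolated) | OCc1cccc(Oc2ccc(Br)cc2)c1O | intermediate
5 | 3-(4-bromophenoxy)-2-hydroxybenzaldehyde | O=Cc1cccc(Oc2ccc(Br)cc2)c1O | intermediate
6 | 3-(4-bromophenoxy)-2-hydroxy-5-iodobenzaldehyde | O=Cc1cc(I)cc(Oc2ccc(Br)cc2)c1O | intermediate
7 | 1-bromo-3-iodobenzene | Brc1cccc(I)c1 | starting material
8 | 2-(3-bromophenoxy)phenol | Oc1ccccc1Oc1cccc(Br)c1 | intermediate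
9 | 2-(3-ethenylphenoxy)phenol | Oc1ccccc1Oc1cccc(C=C)c1 | intermediate
10 | 3-(4-bromophenoxy)-2-hydroxy-5-[2-[3-(2-hydroxyphenoxy)phenyl]ethyl]benzaldehyde | O=Cc1cc(CCc2cccc(Oc3ccccc3O)c2)cc(Oc2ccc(Br)cc2)c1O | intermediate
11 | 3-(4-bromophenoxy)-2-hydroxy-5-[2-[3-(2-hydroxy-5-iodophenoxy)phenyl]ethyl]benzaldehyde | O=Cc1cc(CCc2cccc(Oc3cc(I)ccc3O)c2)cc(Oc2ccc(Br)cc2)c1O | intermediate
12 | 3-(4-bromophenoxy)-5-[2-[3-(5-ethenyl-2-hydroxyphenoxy)phenyl]ethyl]-2-hydroxybenzaldehyde | O=Cc1cc(CCc2cccc(Oc3cc(C=C)ccc3O)c2)cc(Oc2ccc(Br)cc2)c1O | intermediate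
13 | macrocyclic salicylaldehyde (marchantin A with CHO in place of the ring-C hydroxyl meta to the ethylene bridge) | Oc1ccc2cc1Oc1cccc(c1)CCc1cc(C=O)c(O)c(c1)Oc1ccc(cc1)CC2 | intermediate
14 | macrocyclic aryl formate (formate ester of that ring-C oxygen, not isolated) | Oc1ccc2cc1Oc1cccc(c1)CCc1cc(OC=O)c(O)c(c1)Oc1ccc(cc1)CC2 | intermediate
15 | marchantin A (CNP0495401.0) | Oc1ccc2cc1Oc1cccc(c1)CCc1cc(O)c(O)c(c1)Oc1ccc(cc1)CC2 | target

## Step count and risks

Total step count: 10. Longest linear sequence: 8 steps (1, 2, 3, 6, 7, 8, 9, 10); steps 4 and 5 form the second branch.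

**Three steps most likely to fail**

- **Step 9 (radical macrocyclisation).** The aryl radical is short-lived, and hydrogen abstraction from solvent or Bu3SnH gives the debrominated open-chain styrene; a yield of roughly 25–40% is the realistic expectation. The fallback sets out from 12 and comes back at 13. An intramolecular Mizoroki–Heck reaction (Pd(OAc)2, P(o-tol)3, Et3N, DMF, 2 mM, 100 °C) closes the ring as the (E)-stilbene macrocyclic salicylaldehyde F1. Chemoselective alkene hydrogenation (H2 1 atm, Pd/C poisoned with Ph2S, EtOAc) then gives 13 without touching the aldehyde.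

- **Step 6 (intermolecular hydroarylation).** The benzylic adduct radical is reduced slowly by Bu3SnH, so telomerisation of styrene 9 and simple reduction of 6 compete. The fallback sets out from 6 and 9 and comes back at 10. Mizoroki–Heck coupling at the iodide (Pd(OAc)2, Et3N, DMF, 80 °C; the bromide is left) gives the (E)-stilbene F2. Hydrogenation with RhCl(PPh3)3 and H2 (3 atm, benzene/EtOH, rt), which spares the aryl bromide and the aldehyde, gives 10.

- **Step 1 (Cu O-arylation of free catechol; step 4 is the same reaction type).** Catechol can chelate copper and can be arylated twice. The fallback sets out from 2 and 1 and comes back at 3. Oxidation of 2 with mCPBA/TfOH in CH2Cl2 in the presence of bromobenzene gives bis(4-bromophenyl)iodonium triflate F3. Metal-free arylation of catechol 1 (3 equiv) with F3 and t-BuOK in THF at rt gives 3 and returns one equivalent of 2.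

## Further compounds

F1 | step 9 | (E)-stilbene macrocyclic salicylaldehyde (13 with CH=CH in place of the ring-A/ring-D CH2CH2 bridge) | O=Cc1cc2cc(Oc3ccc(cc3)/C=C/c3ccc(O)c(c3)Oc3cccc(c3)CC2)c1O
F2 | step 6 | 3-(4-bromophenoxy)-2-hydroxy-5-[(E)-2-[3-(2-hydroxyphenoxy)phenyl]ethenyl]benzaldehyde | O=Cc1cc(/C=C/c2cccc(Oc3ccccc3O)c2)cc(Oc2ccc(Br)cc2)c1O
F3 | step 1 | bis(4-bromophenyl)iodonium trifluoromethanesulfonate | Brc1ccc([I+]c2ccc(Br)cc2)cc1.[O-]S(=O)(=O)C(F)(F)F
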